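**Plan**
1. Retrosynthesis: the MOM ether on O8' is removed last; before it, the O1'–C2' bond of the hydroxylated chromene (primed locants, benzene ring = ring B) is cut back to an o-prenylphenol.
2. Ring B is then cut at C7'–C8' and C4a'–C5'. C8'(O), C8a'(O) and C4a' with its branch C4'–C3'–C2'(CH3)2 are C1–C7 of 1-(methoxymethoxy)-6-methylhept-5-en-2-one. C5'–C6'–C7' are a malonaldehyde whose central carbon carries ring A.
3. The aminoacrolein goes back through the arylacetaldehyde and 2,2-dimethyl-8-prenylchromene-6-carbaldehyde to 4-hydroxybenzaldehyde; the ketone goes back to a MOM-glycolic Weinreb amide and homoprenyl bromide.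
4. Forward order: pyran A (propargyl ether Claisen cascade on ring A), ring B (benzannulation), pyran B (DDQ), then MOM removal.
5. The target has no stereocentre; its only stereo-elements are the cis ring alkenes, fixed by the pyran rings.

Key step: step 10

Remark: enol ether 8 is carried as an E/Z mixture and the double-bond geometry of 10 and 17 is labile under the reaction conditions, so no geometry needs control; 3-chloro-3-methylbut-1-yne is taken as a commercial reagent.

**Step 1**
Reactants: 1 4-hydroxybenzaldehyde; 2 prenyl bromide (1-bromo-3-methylbut-2-ene)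
Product: 3 4-hydroxy-3-(3-methylbut-2-enyl)benzaldehyde
Conditions: KOH (aq, 10%), H2O, rt
Reagents that add atoms: none
Why: Direct ortho C-alkylation of a phenoxide in water, where solvation of the oxygen disfavours O-alkylation and the para position is blocked by the formyl group; the O-prenyl ether and dialkylated material should be separable by chromatography.

**Step 2**
Reactants: 3 4-hydroxy-3-(3-methylbut-2-enyl)benzaldehyde; 4 3-chloro-3-methylbut-1-yne
Product: 5 4-[(2-methylbut-3-yn-2-yl)oxy]-3-(3-methylbut-2-enyl)benzaldehyde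
Conditions: DBU, CuCl2 (cat.), MeCN, 0 °C to rt
Reagents that add atoms: none
Why: Copper-catalysed propargylic O-alkylation of the phenol by the tertiary propargyl chloride through a copper acetylide, the standard route to aryl 1,1-dimethylpropargyl ethers from hindered or electron-poor phenols.

**Step 3**
Reactants: 5 4-[(2-methylbut-3-yn-2-yl)oxy]-3-(3-methylbut-2-enyl)benzaldehyde
Product: 7 2,2-dimethyl-8-(3-methylbut-2-enyl)-2H-chromene-6-carbaldehyde, via o-allenylphenol 6 (not isolated)
Conditions: PhNEt2, 190 °C
Reagents that add atoms: none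
Why: Aromatic propargyl Claisen rearrangement to the free ortho carbon gives allenylphenol 6, which closes pyran A by 1,5-hydrogen shift and oxa-6π-electrocyclisation; rearrangement to the prenyl-bearing ortho carbon cannot rearomatise and reverts, so the cascade should funnel to 7.

**Step 4**
Reactants: 7 2,2-dimethyl-8-(3-methylbut-2-enyl)-2H-chromene-6-carbaldehyde
Product: 8 6-(2-methoxyethenyl)-2,2-dimethyl-8-(3-methylbut-2-enyl)-2H-chromene (E/Z mixture)
Conditions: Ph3P(CH2OMe)Cl, t-BuOK, THF, 0 °C to rt
Reagents that add atoms: (methoxymethyl)triphenylphosphonium chloride, COC[P+](c1ccccc1)(c1ccccc1)c1ccccc1.[Cl-]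
Why: Wittig reaction of the aryl aldehyde with the methoxymethylene ylide; both enol ether isomers hydrolyse to the same aldehyde, so the geometry does not matter.

**Step 5**
Reactants: 8 6-(2-methoxyethenyl)-2,2-dimethyl-8-(3-methylbut-2-enyl)-2H-chromene
Product: 9 2-[2,2-dimethyl-8-(3-methylbut-2-enyl)-2H-chromen-6-yl]acetaldehyde
Conditions: 2 M HCl (aq), THF, 40 °C; used crude
Reagents that add atoms: water, O
Why: Acid-catalysed enol ether hydrolysis, in which protonation at the benzylic carbon gives an oxocarbenium ion that is hydrated and loses methanol, a process much faster in dilute acid than protonation of the prenyl or chromene alkenes.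

**Step 6**
Reactants: 9 2-[2,2-dimethyl-8-(3-methylbut-2-enyl)-2H-chromen-6-yl]acetaldehyde
Product: 10 (E)-3-(dimethylamino)-2-[2,2-dimethyl-8-(3-methylbut-2-enyl)-2H-chromen-6-yl]prop-2-enal
Conditions: Me2NCH(OMe)2, PhMe, 80 °C
Reagents that add atoms: N,N-dimethylformamide dimethyl acetal, COC(OC)N(C)C
Why: Aminomethylenation of the doubly activated methylene (benzylic and alpha to the formyl group) by the formamide acetal, the usual route from arylacetaldehydes to 2-aryl-3-(dimethylamino)acroleins.

**Step 7**
Reactants: 11 methyl glycolate (methyl 2-hydroxyacetate)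
Product: 12 methyl 2-(methoxymethoxy)acetate
Conditions: MOMCl, i-Pr2NEt, CH2Cl2, 0 °C to rt
Reagents that add atoms: chloromethyl methyl ether, COCCl
Why: Standard O-alkylation of a primary alcohol to its methoxymethyl ether; the acetal does not migrate under base, which keeps the two ring B oxygens distinct later.

**Step 8**
Reactants: 12 methyl 2-(methoxymethoxy)acetate
Product: 13 N-methoxy-2-(methoxymethoxy)-N-methylacetamide
Conditions: MeNH(OMe)·HCl, i-PrMgCl, THF, −20 °C; aq NH4Cl
Reagents that add atoms: N,O-dimethylhydroxylamine hydrochloride, CNOC.Cl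
Why: Direct aminolysis of the ester by the chloromagnesium amide of N,O-dimethylhydroxylamine (Weinreb amide synthesis), to which the MOM acetal is inert.

**Step 9**
Reactants: 13 N-methoxy-2-(methoxymethoxy)-N-methylacetamide; 14 5-bromo-2-methylpent-2-ene
Product: 16 1-(methoxymethoxy)-6-methylhept-5-en-2-one, via Grignard reagent 15 (not isolated)
Conditions: 14, Mg, THF, rt; then 13, THF, 0 °C; aq NH4Cl
Reagents that add atoms: none
Why: Weinreb ketone synthesis, in which the chelated tetrahedral adduct of the homoprenyl Grignard reagent resists a second addition and releases the ketone only on work-up.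

**Step 10**
Reactants: 10 (E)-3-(dimethylamino)-2-[2,2-dimethyl-8-(3-methylbut-2-enyl)-2H-chromen-6-yl]prop-2-enal; 16 1-(methoxymethoxy)-6-methylhept-5-en-2-one
Product: 18 4-[2,2-dimethyl-8-(3-methylbut-2-enyl)-2H-chromen-6-yl]-2-(methoxymethoxy)-6-(3-methylbut-2-enyl)phenol, via dienaminone 17 (not isolated)
Conditions: t-BuOK (2.2 equiv), THF, 0 °C to 60 °C, 10 added slowly to the enolate of 16 (1.2 equiv); aq NH4Cl
Reagents that add atoms: none
Why: The potassium enolate of 16 undergoes aldol condensation with the vinylogous formamide carbonyl of 10 to give dienaminone 17, a second deprotonation at the remaining alpha carbon gives a cross-conjugated trienolate that cyclises, and loss of dimethylamine aromatises the ring to the phenoxide, which drives the sequence. The closest known reaction type is the base-mediated [3+3] phenol synthesis from nitromalonaldehyde or 2-aryl vinamidinium salts and ketones with two alpha methylene groups, together with the aminopentadienone formation and cyclisation-elimination benzannulation of 3-aminoacroleins. Ring B closes by 6π-electrocyclisation of the trienolate (formally a 6-endo addition of the second alpha carbon to the enamine carbon), the two new bonds being C7'–C8' and C4a'–C5'. No stereocentre is formed. The step needs only constitutional fidelity: both alpha carbons of 16 and both terminal carbons of 10 end up in the ring, so either order of bond formation gives the same 4-aryl-2-alkoxy-6-prenylphenol, and slow addition of 10 to a slight excess of enolate should keep a second molecule of 10 from capping the open intermediate. The MOM acetal, the chromene and both prenyl groups are inert to alkoxide base in THF.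

**Step 11**
Reactants: 18 4-[2,2-dimethyl-8-(3-methylbut-2-enyl)-2H-chromen-6-yl]-2-(methoxymethoxy)-6-(3-methylbut-2-enyl)phenol
Product: 20 8-(methoxymethoxy)-2,2-dimethyl-6-[2,2-dimethyl-8-(3-methylbut-2-enyl)-2H-chromen-6-yl]-2H-chromene, via o-quinone methide 19 (not isolated)
Conditions: DDQ (1.05 equiv), PhMe, rt to 60 °C
Reagents that add atoms: none
Why: DDQ dehydrogenation of the o-prenylphenol (hydride abstraction from the benzylic allylic CH2, assisted by the free hydroxyl) gives vinyl o-quinone methide 19, which closes pyran B by oxa-6π-electrocyclisation; the MOM ether blocks o-quinone formation, and the ring A prenyl group, lacking a free ortho hydroxyl, should react far more slowly.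

**Step 12**
Reactants: 20 8-(methoxymethoxy)-2,2-dimethyl-6-[2,2-dimethyl-8-(3-methylbut-2-enyl)-2H-chromen-6-yl]-2H-chromene
Product: 21 2,2-dimethyl-6-[2,2-dimethyl-8-(3-methylbut-2-enyl)-2H-chromen-6-yl]-2H-chromen-8-ol (target)
Conditions: conc. HCl (cat.), MeOH, 40 °C
Reagents that add atoms: none
Why: Acid-catalysed acetal exchange with methanol removes the MOM group; no hydroxyl sits next to the remaining prenyl group, so acid-induced chroman formation is not possible.

**Compound list**
1 | 4-hydroxybenzaldehyde | O=Cc1ccc(O)cc1 | starting material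
2 | prenyl bromide (1-bromo-3-methylbut-2-ene) | CC(C)=CCBr | starting material
3 | 4-hydroxy-3-(3-methylbut-2-enyl)benzaldehyde | O=Cc1ccc(O)c(CC=C(C)C)c1 | intermediate
4 | 3-chloro-3-methylbut-1-yne | C#CC(C)(C)Cl | starting material
5 | 4-[(2-methylbut-3-yn-2-yl)oxy]-3-(3-methylbut-2-enyl)benzaldehyde | O=Cc1ccc(OC(C)(C)C#C)c(CC=C(C)C)c1 | intermediate
6 | 4-hydroxy-3-(3-methylbuta-1,2-dienyl)-5-(3-methylbut-2-enyl)benzaldehyde (o-allenylphenol, not isolated) | O=Cc1cc(CC=C(C)C)c(O)c(C=C=C(C)C)c1 | intermediate
7 | 2,2-dimethyl-8-(3-methylbut-2-enyl)-2H-chromene-6-carbaldehyde | O=Cc1cc(CC=C(C)C)c2OC(C)(C)C=Cc2c1 | intermediate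
8 | 6-(2-methoxyethenyl)-2,2-dimethyl-8-(3-methylbut-2-enyl)-2H-chromene (E/Z mixture) | COC=Cc1cc(CC=C(C)C)c2OC(C)(C)C=Cc2c1 | intermediate
9 | 2-[2,2-dimethyl-8-(3-methylbut-2-enyl)-2H-chromen-6-yl]acetaldehyde | O=CCc1cc(CC=C(C)C)c2OC(C)(C)C=Cc2c1 | intermediate
10 | (E)-3-(dimethylamino)-2-[2,2-dimethyl-8-(3-methylbut-2-enyl)-2H-chromen-6-yl]prop-2-enal | CN(C)/C=C(/C=O)c1cc(CC=C(C)C)c2OC(C)(C)C=Cc2c1 | intermediate
11 | methyl glycolate (methyl 2-hydroxyacetate) | COC(=O)CO | starting material
12 | methyl 2-(methoxymethoxy)acetate | COCOCC(=O)OC | intermediate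
13 | N-methoxy-2-(methoxymethoxy)-N-methylacetamide | COCOCC(=O)N(C)OC | intermediate
14 | 5-bromo-2-methylpent-2-ene | CC(C)=CCCBr | starting material
15 | (4-methylpent-3-enyl)magnesium bromide (not isolated) | CC(C)=CCC[Mg]Br | intermediate
16 | 1-(methoxymethoxy)-6-methylhept-5-en-2-one | COCOCC(=O)CCC=C(C)C | intermediate
17 | 1-(dimethylamino)-2-[2,2-dimethyl-8-(3-methylbut-2-enyl)-2H-chromen-6-yl]-4-(methoxymethoxy)-9-methyldeca-1,3,8-trien-5-one (dienaminone, geometry labile, drawn for first condensation at the alkoxy carbon, not isolated) | COCOC(=CC(=CN(C)C)c1cc(CC=C(C)C)c2OC(C)(C)C=Cc2c1)C(=O)CCC=C(C)C | intermediate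
18 | 4-[2,2-dimethyl-8-(3-methylbut-2-enyl)-2H-chromen-6-yl]-2-(methoxymethoxy)-6-(3-methylbut-2-enyl)phenol | COCOc1cc(cc(CC=C(C)C)c1O)-c1cc(CC=C(C)C)c2OC(C)(C)C=Cc2c1 | intermediate
19 | 4-[2,2-dimethyl-8-(3-methylbut-2-enyl)-2H-chromen-6-yl]-2-(methoxymethoxy)-6-(3-methylbut-2-enylidene)cyclohexa-2,4-dien-1-one (o-quinone methide, not isolated) | COCOC1=CC(=CC(=CC=C(C)C)C1=O)c1cc(CC=C(C)C)c2OC(C)(C)C=Cc2c1 | intermediate
20 | 8-(methoxymethoxy)-2,2-dimethyl-6-[2,2-dimethyl-8-(3-methylbut-2-enyl)-2H-chromen-6-yl]-2H-chromene | COCOc1cc(cc2C=CC(C)(C)Oc12)-c1cc(CC=C(C)C)c2OC(C)(C)C=Cc2c1 | intermediate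
21 | 2,2-dimethyl-6-[2,2-dimethyl-8-(3-methylbut-2-enyl)-2H-chromen-6-yl]-2H-chromen-8-ol | CC(C)=CCc1cc(-c2cc(O)c3c(c2)C=CC(C)(C)O3)cc2c1OC(C)(C)C=C2 | target

**Step count and risks**
Total step count: 12. Longest linear sequence: 9 (steps 1–6, 10, 11, 12); steps 7–9 make the ketone in parallel.

Steps most likely to fail:

Step 10. The aldol addition of the ketone enolate to the weakly electrophilic vinylogous formamide may lag behind self-condensation of 16, or the open dienaminone may stall before cyclisation and amine loss. The fallback sets out from 10, which is condensed with dimethylammonium tetrafluoroborate (Me2NH2BF4, EtOH, reflux) to the symmetrical vinamidinium salt N-{3-(dimethylamino)-2-[2,2-dimethyl-8-(3-methylbut-2-enyl)-2H-chromen-6-yl]prop-2-enylidene}-N-methylmethanaminium tetrafluoroborate F1, a much stronger electrophile at both termini. F1 is then annulated with the potassium enolate of 16 (t-BuOK, THF, 0 to 45 °C), the established vinamidinium–ketone phenol synthesis, and the route is rejoined at 18.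

Step 11. Over-oxidation may compete: hydride abstraction at the benzylic allylic CH2 of the ring A prenyl group, or oxidation of the electron-rich guaiacol-type ring, instead of clean dehydrogenation of the phenolic prenyl unit. The fallback sets out from 18 and replaces the oxidation by selenium chemistry. N-(Phenylseleno)phthalimide with catalytic camphorsulfonic acid (CH2Cl2, −78 to 0 °C) should give, by 6-endo selenoetherification, racemic 8-(methoxymethoxy)-2,2-dimethyl-6-[2,2-dimethyl-8-(3-methylbut-2-enyl)-2H-chromen-6-yl]-3-(phenylselanyl)-3,4-dihydro-2H-chromene F2; the ring A prenyl group has no internal nucleophile and should be left alone. Oxidation (H2O2, pyridine, THF, 0 °C to rt) gives the corresponding selenoxide F3, not isolated, whose syn elimination can only run towards C4' because C2' carries no hydrogen, and the route is rejoined at 20.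

Step 5. The electron-rich arylacetaldehyde may be lost to acid-induced self-aldol condensation, or slow hydrolysis may force stronger acid and lead to hydration of the prenyl group. The fallback sets out from 7 and avoids acid altogether. Wittig methylenation (Ph3PCH3Br, t-BuOK, THF) gives 6-ethenyl-2,2-dimethyl-8-(3-methylbut-2-enyl)-2H-chromene F4. Hydroboration with 9-BBN (THF, rt), selective for the monosubstituted vinyl group over the trisubstituted prenyl and cis-disubstituted chromene alkenes, gives 9-{2-[2,2-dimethyl-8-(3-methylbut-2-enyl)-2H-chromen-6-yl]ethyl}-9-borabicyclo[3.3.1]nonane F5, not isolated. Oxidation (NaOH, H2O2) gives 2-[2,2-dimethyl-8-(3-methylbut-2-enyl)-2H-chromen-6-yl]ethanol F6, and Dess–Martin periodinane (NaHCO3, CH2Cl2) gives 9, which is taken at once into step 6.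

**Further compounds**
F1 | step 10 | N-{3-(dimethylamino)-2-[2,2-dimethyl-8-(3-methylbut-2-enyl)-2H-chromen-6-yl]prop-2-enylidene}-N-methylmethanaminium tetrafluoroborate | C[N+](C)=CC(=CN(C)C)c1cc(CC=C(C)C)c2OC(C)(C)C=Cc2c1.F[B-](F)(F)F
F2 | step 11 | rac-8-(methoxymethoxy)-2,2-dimethyl-6-[2,2-dimethyl-8-(3-methylbut-2-enyl)-2H-chromen-6-yl]-3-(phenylselanyl)-3,4-dihydro-2H-chromene | COCOc1cc(cc2CC([Se]c3ccccc3)C(C)(C)Oc12)-c1cc(CC=C(C)C)c2OC(C)(C)C=Cc2c1
F3 | step 11 | selenoxide of F2 (3-(benzeneseleninyl) compound, diastereomer mixture, not isolated) | COCOc1cc(cc2CC([Se](=O)c3ccccc3)C(C)(C)Oc12)-c1cc(CC=C(C)C)c2OC(C)(C)C=Cc2c1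
F4 | step 5 | 6-ethenyl-2,2-dimethyl-8-(3-methylbut-2-enyl)-2H-chromene | C=Cc1cc(CC=C(C)C)c2OC(C)(C)C=Cc2c1
F5 | step 5 | 9-{2-[2,2-dimethyl-8-(3-methylbut-2-enyl)-2H-chromen-6-yl]ethyl}-9-borabicyclo[3.3.1]nonane (not isolated) | CC(C)=CCc1cc(CCB2C3CCCC2CCC3)cc2C=CC(C)(C)Oc12
F6 | step 5 | 2-[2,2-dimethyl-8-(3-methylbut-2-enyl)-2H-chromen-6-yl]ethanol | OCCc1cc(CC=C(C)C)c2OC(C)(C)C=Cc2c1
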